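**Plan**

1. Labels: ring A is the cyclohexadienone (C-1 carbonyl, C-2 allyl, C-4 the methoxylated quaternary carbon, C-5 methoxy), C-7 is CH(OAc), C-8 is CH(CH3), ring B is the 3,4-dimethoxyphenyl ring. Cuts, in order: O-7–acetyl; C-4–OMe (ring A back to a phenol, the methoxy traced to a methoxymethyl ether on O-7); C-7–C-8; C-8–C-4; the allyl C–C bond (Claisen).
2. Forward: ring A is carried as an aromatic, silyl-protected 2-allyl-5-methoxyphenol. Its boronic ester is homologated twice with lithiated carbamates, first by the C-8/CH3 unit, then by C-7 carrying ring B. The dienone ring arises last, by oxidative dearomatisation.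
3. Feature behind the key event: C-7 is benzylic to ring B and bears oxygen, so its O-carbamate can be lithiated to a carbenoid; C-8 is benzylic to aromatic ring A and can hold a boronic ester. The 1,2-shift from boron to C-7 makes the C-7–C-8 bond and leaves boron on C-7, where oxidation turns it into O-7.
4. Feature used afterwards: O-7 and C-4 stand 1,3 across C-8, so a methoxymethyl group on O-7 can hand its methoxy group to C-4 through a six-membered oxonium ion.
5. Stereochemistry: C-8 from the (+)-sparteine-controlled ethyl carbenoid; C-7 from the ligand-controlled benzylic carbenoid (retention at boron, inversion in the shift); C-4 from C-8 through A(1,3) strain combined with delivery from the O-7 tether.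

Key step: step 7

Assumption: ethyl N,N-di(propan-2-yl)carbamate (7) is taken as a purchasable compound, and in step 7 the antipode of the ligand 2,2-bis(4-isopropyl-4,5-dihydrooxazol-2-yl)propane is chosen so that the benzylic lithium compound is borylated as its (R) form.

Shorthand: ArA = 2-methoxy-5-(prop-2-en-1-yl)-4-[tri(propan-2-yl)silyloxy]phenyl; ArB = 3,4-dimethoxyphenyl; Cb = N,N-di(propan-2-yl)carbamoyl; Bpin = 4,4,5,5-tetramethyl-1,3,2-dioxaborolan-2-yl.

**Step 1**
Reactants: 1 4-bromo-3-methoxyphenol
Product: 2 1-bromo-2-methoxy-4-(prop-2-en-1-yloxy)benzene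
Conditions: allyl bromide, K2CO3, acetone, reflux
Reagents that add atoms: allyl bromide, C=CCBr
Why: Williamson ether synthesis, SN2 alkylation of the phenoxide by the allylic bromide.

**Step 2**
Reactants: 2 1-bromo-2-methoxy-4-(prop-2-en-1-yloxy)benzene
Product: 3 4-bromo-5-methoxy-2-(prop-2-en-1-yl)phenol
Conditions: PhNEt2, 190 °C
Reagents that add atoms: none
Why: aromatic Claisen rearrangement ([3,3] shift, then tautomerisation to the phenol); the allyl group should go mainly to the unflanked ortho carbon, para to the methoxy group, because the other ortho carbon lies between two oxygen substituents and the bromine holds the methoxy methyl over it.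

**Step 3**
Reactants: 3 4-bromo-5-methoxy-2-(prop-2-en-1-yl)phenol
Product: 4 [4-bromo-5-methoxy-2-(prop-2-en-1-yl)phenoxy]tri(propan-2-yl)silane (ArA–Br)
Conditions: i-Pr3SiCl, imidazole, DMF, 40 °C
Reagents that add atoms: triisopropylsilyl chloride, CC(C)[Si](Cl)(C(C)C)C(C)C
Why: silylation of the phenol (imidazole-promoted silyl transfer); the bulky silyl ether should survive organolithium, boronate and basic peroxide conditions and come off with fluoride.

**Step 4**
Reactants: 4 ArA–Br
Product: 6 ArA–Bpin, via aryllithium 5 (not isolated)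
Conditions: n-BuLi, THF, −78 °C; then i-PrOBpin, −78 °C to rt
Reagents that add atoms: 2-isopropoxy-4,4,5,5-tetramethyl-1,3,2-dioxaborolane, CC(C)OB1OC(C)(C)C(C)(C)O1
Why: bromine–lithium exchange is faster than any deprotonation at −78 °C, and the aryllithium is trapped at boron of the isopropoxyboronate (borylation of an organolithium).

**Step 5**
Reactants: 6 ArA–Bpin; 7 ethyl N,N-di(propan-2-yl)carbamate
Product: 10 2-[(1S)-1-ArA-ethyl]-4,4,5,5-tetramethyl-1,3,2-dioxaborolane, via lithiated ethyl carbamate 8 (not isolated), via boronate complex 9 (not isolated)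
Conditions: 7, s-BuLi, (+)-sparteine, Et2O, −78 °C; then 6, −78 °C; then MgBr2·OEt2, reflux
Reagents that add atoms: none
Why: lithiation–borylation (1,2-metallate rearrangement): sparteine-controlled deprotonation should give the (R)-lithio carbamate 8, boron is attacked with retention, and the electron-rich aryl group then shifts from boron to carbon anti to the leaving carbamate (inversion), which sets C-8 as (S).

**Step 6**
Reactants: 11 (3,4-dimethoxyphenyl)methanol
Product: 12 (3,4-dimethoxyphenyl)methyl N,N-di(propan-2-yl)carbamate (ArB–CH2–OCb)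
Conditions: i-Pr2NCOCl, Et3N, CH2Cl2, reflux
Reagents that add atoms: N,N-diisopropylcarbamoyl chloride, CC(C)N(C(C)C)C(Cl)=O
Why: O-carbamoylation of a primary benzylic alcohol (acyl substitution) installs the group that later directs lithiation and serves as the leaving group.

**Step 7**
Reactants: 10 (S)-ArA–CH(CH3)–Bpin; 12 ArB–CH2–OCb
Product: 16 (1R,2S)-1-ArB-2-ArA-propan-1-ol, via lithiated benzyl carbamate 13 (not isolated), via boronate complex 14 (not isolated), via secondary boronic ester 15 (not isolated)
Conditions: 12, s-BuLi, 2,2-bis(4-isopropyl-4,5-dihydrooxazol-2-yl)propane (single antipode), Et2O, −78 °C; then 10, −78 °C to rt; then NaOH, H2O2, THF–H2O, 0 °C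
Reagents that add atoms: hydrogen peroxide, OO
Why: s-BuLi removes a benzylic proton next to the carbamate oxygen of 12; the lithio carbamate 13, held in the (R) form by the chiral ligand, adds to boron of 10 with retention to give boronate complex 14, in which the C-8 group migrates from boron to C-7 anti-periplanar to the departing carbamate (inversion at C-7, retention at C-8), and oxidation of the new C–B bond of 15 with retention gives the alcohol. The closest known reaction type is the lithiation–borylation homologation of secondary boronic esters with lithiated carbamates (1,2-metallate rearrangement) followed by oxidation. No ring is closed. C-7 is controlled by the configuration of the carbenoid carbon of 13 (ligand control over a configurationally labile benzyllithium) and C-8 is carried over unchanged from 10, so the syn (1R,2S) pair should arise by reagent control. The step needs lithiation only at the benzylic CH2 of ring B and reaction only at boron: the carbamate carbonyl directs the base to that CH2, the phenol of ring A is masked as a silyl ether, the allyl group and the aryl ethers are inert to boronate chemistry, and boronic ester 15 is too hindered for a second homologation. Boron, the activating group, ends as the oxygen on C-7, so no helper atom has to be removed from the chain.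

**Step 8**
Reactants: 16 (1R,2S)-1-ArB-2-ArA-propan-1-ol
Product: 17 {4-[(1R,2S)-1-(3,4-dimethoxyphenyl)-1-(methoxymethoxy)propan-2-yl]-5-methoxy-2-(prop-2-en-1-yl)phenoxy}tri(propan-2-yl)silane
Conditions: MeOCH2Cl, i-Pr2NEt, Bu4NI (cat.), CH2Cl2, 0 °C to rt
Reagents that add atoms: chloromethyl methyl ether, COCCl
Why: alkylation of the secondary alcohol with the chloromethyl ether (acetal-type ether formation); it places on O-7 the methoxy group that step 10 moves to C-4.

**Step 9**
Reactants: 17 methoxymethyl ether silyl ether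
Product: 18 4-[(1R,2S)-1-(3,4-dimethoxyphenyl)-1-(methoxymethoxy)propan-2-yl]-5-methoxy-2-(prop-2-en-1-yl)phenol
Conditions: Bu4NF, AcOH, THF, 0 °C
Reagents that add atoms: none
Why: fluoride cleaves the aryl silyl ether (Si–F bond formation), buffered with acetic acid so that the phenoxide is protonated at once; the methoxymethyl ether is inert.

**Step 10**
Reactants: 18 phenol with the methoxymethyl ether on O-7
Product: 21 (4R)-4-[(1R,2R)-1-(3,4-dimethoxyphenyl)-1-hydroxypropan-2-yl]-4,5-dimethoxy-2-(prop-2-en-1-yl)cyclohexa-2,5-dien-1-one, via spirocyclic oxonium ion 19 (not isolated), via trifluoroacetoxymethyl ether 20 (not isolated)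
Conditions: PhI(OCOCF3)2, NaHCO3, CH2Cl2, −40 to 0 °C; then aq NaHCO3
Reagents that add atoms: none
Why: Proposed new method: the trivalent iodine reagent oxidises the phenol to an aryloxy-λ3-iodane (phenoxenium equivalent) that is electrophilic at C-4; with no external nucleophile present, the methoxy oxygen of the methoxymethyl ether on O-7 is the only oxygen that reaches C-4 through a six-membered transition state, giving oxonium ion 19, which breaks its O–CH2 bond with lone-pair help from O-7, so that the methoxy group stays on C-4 while the O-7 oxocarbenium ion is caught by trifluoroacetate (20) and hydrolysed with loss of formaldehyde on work-up; C-4 is set from C-8, because A(1,3) strain turns the C-8 hydrogen toward the C-5 methoxy group and thereby puts C-7 with its tether on the face that leads to (4R), whereas external methanol would be expected on the opposite face; the closest known reaction types are the oxidative dearomatising spirocyclisation of para-substituted phenols with tethered oxygen nucleophiles by PhI(OAc)2 or PhI(OCOCF3)2 and the participation of acetal oxygens toward cationic centres with fragmentation to an oxocarbenium ion (haloetherification of ene acetals, alkoxide abstraction from acetals by carbocations).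

**Step 11**
Reactants: 21 dienone alcohol
Product: 22 (4R)-4-[(1R,2R)-1-(acetyloxy)-1-(3,4-dimethoxyphenyl)propan-2-yl]-4,5-dimethoxy-2-(prop-2-en-1-yl)cyclohexa-2,5-dien-1-one
Conditions: Ac2O, pyridine, DMAP (cat.), CH2Cl2, 0 °C
Reagents that add atoms: acetic anhydride, CC(=O)OC(C)=O
Why: DMAP-catalysed acylation of the secondary benzylic alcohol (acyl transfer), the only free hydroxyl, under weakly basic conditions that should leave the dienone and the quinol methyl ether untouched.

**Compound list**

1 | 4-bromo-3-methoxyphenol | COc1cc(O)ccc1Br | starting material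
2 | 1-bromo-2-methoxy-4-(prop-2-en-1-yloxy)benzene | C=CCOc1ccc(Br)c(OC)c1 | intermediate
3 | 4-bromo-5-methoxy-2-(prop-2-en-1-yl)phenol | C=CCc1cc(Br)c(OC)cc1O | intermediate
4 | [4-bromo-5-methoxy-2-(prop-2-en-1-yl)phenoxy]tri(propan-2-yl)silane | C=CCc1cc(Br)c(OC)cc1O[Si](C(C)C)(C(C)C)C(C)C | intermediate
5 | {2-methoxy-5-(prop-2-en-1-yl)-4-[tri(propan-2-yl)silyloxy]phenyl}lithium | C=CCc1cc([Li])c(OC)cc1O[Si](C(C)C)(C(C)C)C(C)C | intermediate
6 | 2-{2-methoxy-5-(prop-2-en-1-yl)-4-[tri(propan-2-yl)silyloxy]phenyl}-4,4,5,5-tetramethyl-1,3,2-dioxaborolane | C=CCc1cc(B2OC(C)(C)C(C)(C)O2)c(OC)cc1O[Si](C(C)C)(C(C)C)C(C)C | intermediate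
7 | ethyl N,N-di(propan-2-yl)carbamate | CCOC(=O)N(C(C)C)C(C)C | starting material
8 | (R)-1-lithioethyl N,N-di(propan-2-yl)carbamate, (+)-sparteine complex (ligand not drawn) | [Li][C@H](C)OC(=O)N(C(C)C)C(C)C | intermediate
9 | lithium pinacolatoborate carrying ArA and the (1R)-1-(Cb-oxy)ethyl group on boron | C=CCc1cc([B-]2(OC(C)(C)C(C)(C)O2)[C@H](C)OC(=O)N(C(C)C)C(C)C)c(OC)cc1O[Si](C(C)C)(C(C)C)C(C)C.[Li+] | intermediate
10 | 2-[(1S)-1-{2-methoxy-5-(prop-2-en-1-yl)-4-[tri(propan-2-yl)silyloxy]phenyl}ethyl]-4,4,5,5-tetramethyl-1,3,2-dioxaborolane | C=CCc1cc([C@H](C)B2OC(C)(C)C(C)(C)O2)c(OC)cc1O[Si](C(C)C)(C(C)C)C(C)C | intermediate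
11 | (3,4-dimethoxyphenyl)methanol | COc1ccc(CO)cc1OC | starting material
12 | (3,4-dimethoxyphenyl)methyl N,N-di(propan-2-yl)carbamate | COc1ccc(COC(=O)N(C(C)C)C(C)C)cc1OC | intermediate
13 | (R)-(3,4-dimethoxyphenyl)(lithio)methyl N,N-di(propan-2-yl)carbamate, bis(oxazoline) complex (ligand not drawn) | [Li][C@@H](OC(=O)N(C(C)C)C(C)C)c1ccc(OC)c(OC)c1 | intermediate
14 | lithium pinacolatoborate carrying the (1S)-1-ArA-ethyl group and the (R)-ArB–CH(OCb) group on boron | C=CCc1cc([C@H](C)[B-]2(OC(C)(C)C(C)(C)O2)[C@@H](OC(=O)N(C(C)C)C(C)C)c3ccc(OC)c(OC)c3)c(OC)cc1O[Si](C(C)C)(C(C)C)C(C)C.[Li+] | intermediate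
15 | 2-[(1R,2R)-1-(3,4-dimethoxyphenyl)-2-{2-methoxy-5-(prop-2-en-1-yl)-4-[tri(propan-2-yl)silyloxy]phenyl}propyl]-4,4,5,5-tetramethyl-1,3,2-dioxaborolane | C=CCc1cc([C@H](C)[C@@H](B2OC(C)(C)C(C)(C)O2)c3ccc(OC)c(OC)c3)c(OC)cc1O[Si](C(C)C)(C(C)C)C(C)C | intermediate
16 | (1R,2S)-1-(3,4-dimethoxyphenyl)-2-{2-methoxy-5-(prop-2-en-1-yl)-4-[tri(propan-2-yl)silyloxy]phenyl}propan-1-ol | C=CCc1cc([C@H](C)[C@@H](O)c2ccc(OC)c(OC)c2)c(OC)cc1O[Si](C(C)C)(C(C)C)C(C)C | intermediate
17 | {4-[(1R,2S)-1-(3,4-dimethoxyphenyl)-1-(methoxymethoxy)propan-2-yl]-5-methoxy-2-(prop-2-en-1-yl)phenoxy}tri(propan-2-yl)silane | C=CCc1cc([C@H](C)[C@@H](OCOC)c2ccc(OC)c(OC)c2)c(OC)cc1O[Si](C(C)C)(C(C)C)C(C)C | intermediate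
18 | 4-[(1R,2S)-1-(3,4-dimethoxyphenyl)-1-(methoxymethoxy)propan-2-yl]-5-methoxy-2-(prop-2-en-1-yl)phenol | C=CCc1cc([C@H](C)[C@@H](OCOC)c2ccc(OC)c(OC)c2)c(OC)cc1O | intermediate
19 | spirocyclic O-methyl-1,3-dioxan-1-ium trifluoroacetate: the methoxy oxygen of the methoxymethyl group bonded to C-4 of the (4R)-2-allyl-5-methoxycyclohexa-2,5-dienone ring, with C-7 (R, bearing ArB) and C-8 (R, bearing CH3) in the six-membered ring | C=CCC1=C[C@]2([O+](C)CO[C@@H](c3ccc(OC)c(OC)c3)[C@H]2C)C(OC)=CC1=O.[O-]C(=O)C(F)(F)F | intermediate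
20 | (4R)-4-[(1R,2R)-1-(3,4-dimethoxyphenyl)-1-{[(trifluoroacetyl)oxy]methoxy}propan-2-yl]-4,5-dimethoxy-2-(prop-2-en-1-yl)cyclohexa-2,5-dien-1-one | C=CCC1=C[C@@](OC)([C@H](C)[C@@H](OCOC(=O)C(F)(F)F)c2ccc(OC)c(OC)c2)C(OC)=CC1=O | intermediate
21 | (4R)-4-[(1R,2R)-1-(3,4-dimethoxyphenyl)-1-hydroxypropan-2-yl]-4,5-dimethoxy-2-(prop-2-en-1-yl)cyclohexa-2,5-dien-1-one | C=CCC1=C[C@@](OC)([C@H](C)[C@@H](O)c2ccc(OC)c(OC)c2)C(OC)=CC1=O | intermediate
22 | (4R)-4-[(1R,2R)-1-(acetyloxy)-1-(3,4-dimethoxyphenyl)propan-2-yl]-4,5-dimethoxy-2-(prop-2-en-1-yl)cyclohexa-2,5-dien-1-one | C=CCC1=C[C@@](OC)([C@H](C)[C@@H](OC(C)=O)c2ccc(OC)c(OC)c2)C(OC)=CC1=O | target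

**Step count and risks**

Total steps: 11. Longest linear sequence: 10 steps (from 1 through steps 1–5 and 7–11).

Steps most likely to fail:

1. Step 10 (Proposed new method). What may go wrong:
   - capture of the oxidised phenol by the wrong nucleophile, namely Friedel–Crafts spirocyclisation of ring B onto C-4 or addition of external trifluoroacetate, outrunning the six-membered methoxy delivery;
   - ionisation of the benzylic C-7–O bond once O-7 carries positive charge;
   - conjugate addition of the freed C-7 hydroxyl to the dienone during work-up.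

   Fallback with known chemistry, setting out from 16 and coming back at 22: 16 is acetylated (Ac2O, pyridine, DMAP) to (1R,2S)-1-ArB-2-ArA-propyl acetate F1. The silyl ether is cleaved (Bu4NF, AcOH, THF) to the phenol acetate F2. F2 is then submitted to the ordinary oxidative dearomatisation of a para-alkylphenol in methanol (PhI(OAc)2, MeOH, 0 °C), in which methanol adds to C-4 from outside. Without the tether the face is chosen by the substrate alone, so 22 should form together with its (4S) epimer F3, which may well predominate, and the two would have to be separated by chromatography.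

2. Step 7 (key step). What may go wrong:
   - incomplete configurational control of the lithiated benzyl carbamate (epimerisation competing with borylation, or borylation with inversion);
   - reversible boronate formation with the hindered secondary boronic ester;
   - a slow 1,2-shift that lets the carbenoid decompose by carbamoyl migration.

   Fallback with known chemistry, setting out from 10 and coming back at 16: one-carbon Matteson homologation of 10 (LiCH2Cl from ICH2Cl and n-BuLi, THF, −78 °C to rt, retention at C-8) should give the primary boronic ester (R)-ArA–CH(CH3)–CH2–Bpin F4. Oxidation (NaOH, H2O2) gives (2S)-2-ArA-propan-1-ol F5, and Dess–Martin periodinane buffered with NaHCO3 gives the aldehyde (2S)-2-ArA-propanal F6. Addition of 3,4-(MeO)2C6H3MgBr (THF, −78 °C) then forms the C-7–aryl bond. Acyclic 1,2-induction, with the nucleophile entering anti to the aryl group on the α-carbon, should favour 16 over its C-1 epimer F7, which is removed by chromatography. The α-aryl aldehyde must be used at once to avoid enolisation.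

3. Step 2. What may go wrong: regiochemical leakage of the [3,3] shift to the ortho carbon between the two oxygen substituents, and thermal cyclisation of the ortho-allylphenol to a dihydrobenzofuran.

   Fallback with known chemistry, setting out from 1 and coming back at 3: electrophilic iodination of 1 (N-iodosuccinimide, MeCN, 0 °C) should go to the carbon ortho to the hydroxyl and para to the methoxy group, giving 4-bromo-2-iodo-5-methoxyphenol F8. A Stille coupling with CH2=CHCH2SnBu3 (Pd(PPh3)4, zerovalent palladium, DMF, 80 °C) then allylates the more reactive C–I bond and leaves the C–Br bond for step 4.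

**Further compounds**

F1 | step 10 | (1R,2S)-1-(3,4-dimethoxyphenyl)-2-{2-methoxy-5-(prop-2-en-1-yl)-4-[tri(propan-2-yl)silyloxy]phenyl}propyl acetate | C=CCc1cc([C@H](C)[C@@H](OC(C)=O)c2ccc(OC)c(OC)c2)c(OC)cc1O[Si](C(C)C)(C(C)C)C(C)C
F2 | step 10 | (1R,2S)-1-(3,4-dimethoxyphenyl)-2-[4-hydroxy-2-methoxy-5-(prop-2-en-1-yl)phenyl]propyl acetate | C=CCc1cc([C@H](C)[C@@H](OC(C)=O)c2ccc(OC)c(OC)c2)c(OC)cc1O
F3 | step 10 | (4S)-4-[(1R,2R)-1-(acetyloxy)-1-(3,4-dimethoxyphenyl)propan-2-yl]-4,5-dimethoxy-2-(prop-2-en-1-yl)cyclohexa-2,5-dien-1-one | C=CCC1=C[C@](OC)([C@H](C)[C@@H](OC(C)=O)c2ccc(OC)c(OC)c2)C(OC)=CC1=O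
F4 | step 7 | 2-[(2R)-2-{2-methoxy-5-(prop-2-en-1-yl)-4-[tri(propan-2-yl)silyloxy]phenyl}propyl]-4,4,5,5-tetramethyl-1,3,2-dioxaborolane | C=CCc1cc([C@H](C)CB2OC(C)(C)C(C)(C)O2)c(OC)cc1O[Si](C(C)C)(C(C)C)C(C)C
F5 | step 7 | (2S)-2-{2-methoxy-5-(prop-2-en-1-yl)-4-[tri(propan-2-yl)silyloxy]phenyl}propan-1-ol | C=CCc1cc([C@H](C)CO)c(OC)cc1O[Si](C(C)C)(C(C)C)C(C)C
F6 | step 7 | (2S)-2-{2-methoxy-5-(prop-2-en-1-yl)-4-[tri(propan-2-yl)silyloxy]phenyl}propanal | C=CCc1cc([C@H](C)C=O)c(OC)cc1O[Si](C(C)C)(C(C)C)C(C)C
F7 | step 7 | (1S,2S)-1-(3,4-dimethoxyphenyl)-2-{2-methoxy-5-(prop-2-en-1-yl)-4-[tri(propan-2-yl)silyloxy]phenyl}propan-1-ol | C=CCc1cc([C@H](C)[C@H](O)c2ccc(OC)c(OC)c2)c(OC)cc1O[Si](C(C)C)(C(C)C)C(C)C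
F8 | step 2 | 4-bromo-2-iodo-5-methoxyphenol | COc1cc(O)c(I)cc1Br
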